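## Structural features

The target is a twelve-carbon chain (C1 = lactone carbonyl to C12 = methyl) folded into two oxygen heterocycles: ring A, a 5,6-dihydro-2H-pyran-2-one (C1–C5 with the Z-alkene C2=C3), and ring B, a 2,5-cis-disubstituted tetrahydrofuran (ring O, C7–C10). The rings are joined through the free secondary carbinol C6. The other flank of ring B carries the C11 carbinol, esterified with (Z)-4-hydroxycinnamic acid, and the C12 methyl. Five stereocentres lie on the chain: C5 (R) and C6 (S) are adjacent and erythro, C6/C7 (R) are threo, C7/C10 (S) are cis across the ring oxygen, and C10/C11 (S) are threo. The fragile groups are the Z-cinnamate (light, nucleophiles or strong acid turn it to E), the unsaturated lactone (a Michael acceptor that the C6 hydroxyl could attack at C3 under base), the free phenol and both ester linkages. The real difficulty is twofold: a cis ring B flanked on both sides by carbinols of fixed relative configuration, and two secondary hydroxyls that must end up different (C6 free, C11 acylated). The key step exploits the fact that the ring-B oxygen and C7 together are an aldehyde carbonyl in disguise and that C8 and C9 are bare methylenes. C8–C9–C10 can therefore enter as a cyclopropane whose C8 carries two removable esters and whose C10 carries a vinyl group, the latent C11–C12 carbinol, while the aldehyde brings C3–C7 with C5 and C6 from a sugar.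

## Logic of the disconnections

29 to 27. The acyl–oxygen bond C1–O5 of ring A is cut, and O5/O6 are re-joined as an acetonide and the phenol as its methoxymethyl ether. With a Z C2=C3 alkene the O5 hydroxyl sits next to C1 and closes the six-membered ring once freed, and the C6 hydroxyl appears only in this last operation, after C11 is already acylated. One ring and three protecting groups vanish in one step. The demand is an acid treatment that hydrolyses both acetals and drives lactonisation without isomerising the Z-cinnamate or cleaving the C11 ester.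

27 to 26 and 21. The C2=C3 bond is cut. A Z-selective phosphonate olefination brings C1 and C2 from 21 and leaves C3 as an aldehyde. The demand is high Z selectivity and no β-elimination of O5.

26 to 25 to 24. No skeletal bond is cut; C3 is returned to its silyl ether, a spectator that survives steps 7 to 16. The demand is that fluoride and the oxidant leave two esters and a Z-alkene untouched.

24 to 18 and 23. The acyl–oxygen bond at C11 is cut. In 18 the C11 hydroxyl is the only free hydroxyl (O5/O6 in the acetonide, O3 silylated), so the C6/C11 distinction is settled by timing and not by reagent selectivity. The acid 23 can be purified as the pure Z-isomer before coupling. The demand is activation of 23 without Z-to-E isomerisation.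

23 to 22 to 20 and 21; 20 to 19. The cinnamate Cα=Cβ bond is cut to 20 and 21, and the aryl ether bond of 20 is cut to 19. The demand is ester hydrolysis that keeps the Z geometry.

18 to 17 to 16. The C11–H bond and then the C11=O bond are removed, back to the vinyl group of 16. The vinyl group is the donor the key step needs and a masked methyl carbinol. The demand is Markovnikov oxidation of an alkene allylic to the ring oxygen without epimerising C10, and hydride delivery anti to the C10–O bond to give the threo alcohol.

16 to 14 to 13 to 12. Two C8–carboxyl bonds are put back. This brings no simplification; the geminal diester is the price of the key step because it activates the three-carbon unit. The demand is stepwise removal that spares the vinyl group, the acetonide, the silyl ether and the C7 and C10 centres.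

12 to 5 and 11. The O–C10 and C7–C8 bonds are cut. The molecule divides into a three-carbon donor–acceptor unit and a five-carbon chiral-pool aldehyde; one ring, two bonds and two stereocentres are gained. The demand is inversion at C10 without ionisation, cis ring closure that overrides the facial bias of C6, and a Lewis acid that the acetonide and silyl ether tolerate.

5 to 4 to 1 and 2. The C8–C9 and C8–C10 bonds of the cyclopropane are cut (double alkylation), followed by resolution. The demand is E geometry in 2, which steers the second alkylation to the three-membered ring, and separation of the enantiomers.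

11 to 10 to 9 to 7 to 6. No carbon–carbon bond is cut: C3–C7 are the five carbons of 6, and its two secondary carbinols become C5 and C6 with the erythro relationship and absolute configuration already correct. The demand is telling the two primary hydroxyls of 9 apart and oxidising 10 without epimerising C6.

## Other disconnections considered

Alternative 1: Baeyer–Villiger route. The cut is the ring O–C5 bond of the lactone, traced back to the C1–C5 carbon–carbon bond of the 2-substituted cyclopentanone A2. A2 is itself the silylated aldol of the tetrahydrofuran aldehyde A3 with cyclopentanone A4 (C5–C6 bond). Forward, a buffered peracid adds to the ketone of A2 and the more substituted C5 migrates to oxygen with retention, giving the saturated δ-lactone A1.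
- In its favour: regiochemistry and retention at C5 are highly dependable. The C6 and C11 oxygens are differentiated from the start by a silyl and a p-methoxybenzyl ether. The Z-coumarate can be attached after the lactone exists, so the Z-alkene meets fewer reagents. On these three points the alternative is the better plan.
- Against it: A1 lacks the C2=C3 alkene, so a dehydrogenation sequence must follow. The aldol must set C5 and C6 together as the syn aldol with chelation-type face selection on A3, whereas a cyclic E-enolate in a closed transition state prefers the anti aldol. C5 in A2 is an epimerisable α-keto centre. A3, with its cis ring and the C10/C11 centres, must still be made by some other ring-forming method.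
- Comparison: structurally, the chosen plan takes C5 and C6 from a sugar and forms ring B in the step that joins the halves; the alternative builds C5 and C6 by a demanding aldol and leaves ring B open. Mechanistically, the oxygen insertion is more predictable than the annulation of step 7. In step count the alternative should be longer, since the synthesis of A3, two deprotections and the dehydrogenation come on top.

Alternative 2: ring-opening cross-metathesis. The cut runs through the C5=C6 alkene and the C11=C12 vinyl group of A5, both traced back to the strained alkene of the meso bicycle A6, with C3–C5 arriving as the butenyl ether A7. Forward, the chiral carbene RuCl2(NHC*)(=CH-2-iPrOC6H4) adds to one enantiotopic end of A6, the bicycle opens and the new carbene is captured by A7. No ring closes, because ring B is already present in A6.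
- In its favour: the cis relationship of C7 and C10 is inherited from the bicycle and cannot fail, which is better than the chosen plan, where cis closure must win against the C6 bias. Both ring stereocentres come from a catalyst and achiral materials, without resolution and without an activating group to remove, so the core is reached in fewer steps than through 12 to 16 (better step economy to that point). The C10 vinyl group of A5 is the same handle as in 16, so the elaboration of C11 is equal in both plans.
- Against it: enantioselectivity and E/Z control in such reactions are catalyst-specific, and oligomerisation of A6 competes. C5 and C6 must still be oxidised, and syn-dihydroxylation of the E-alkene gives a threo diol where the target is erythro. This forces a Z-alkene, an inversion at C5 or an epoxide detour. The terminal and internal alkenes must also be told apart.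
- Comparison: the chosen plan imports the erythro C5/C6 diol ready-made and pays with three steps of ester removal; the alternative reaches the ring cheaply and pays at C5/C6. The overall step count should be about equal. The mechanistic risk lies in catalyst control there and in stereospecific ring opening here.

Alternative 3: permanganate oxidative cyclisation. The cut removes at once both ring C–O bonds (O–C7, O–C10) and the C6–OH and C11–OH bonds, leading back to the (2E,6E)-octadienoyl sultam A9. Forward, KMnO4 in buffered acetone adds to the electron-poor C6=C7 alkene, the manganese ester adds across C10=C11, and hydrolysis releases the cis-tetrahydrofuran diol A8. Each alkene is oxidised suprafacially, so the two E-alkenes translate into threo–cis–threo, which is exactly the C6/C7, C7/C10 and C10/C11 pattern of the target; the camphorsultam selects the face.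
- In its favour: four stereocentres and the ring arise in one step from an achiral diene, against two in the chosen key step. C11 arrives as the carbinol in the right configuration, so the Wacker/reduction pair and the three decarboxylation steps disappear. The C6 hydroxyl, α to the imide, is less nucleophilic than the C11 hydroxyl, which may allow direct acylation at C11. On step economy and on stereocentres per step this alternative is the better plan.
- Against it: such cyclisations are prone to over-oxidation and to imperfect auxiliary control. C5 enters at the carboxyl level, so the auxiliary must be cleaved reductively and C5 created later by a separate stereoselective addition (anti to C6), followed by construction of ring A with the C6 hydroxyl protected.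
- Comparison: structurally the plans are complementary. The alternative is strongest at C6/C7/C10/C11 and weakest at C5; the chosen plan has C5/C6 from the sugar and spends steps on C8 and C11. Mechanistically both rest on stereospecific processes of comparable precedent. In step count the alternative should be shorter.

Key step: step 7

Remark: atoms are numbered along the chain from C1 to C12 in every intermediate; where the descriptor of C6 changes between intermediates this reflects CIP priorities, not inversion; DMP = Dess–Martin periodinane, TBDPS = tert-butyldiphenylsilyl, MOM = methoxymethyl, Quinox = 2-(4,5-dihydrooxazol-2-yl)quinoline.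

## Route

Step 1
Reactants: 1 dimethyl malonate; 2 (E)-1,4-dibromobut-2-ene
Product: 4 rac-dimethyl 2-vinylcyclopropane-1,1-dicarboxylate, via monoalkylated bromobutenyl malonate 3 (not isolated)
Conditions: NaOMe (2.1 equiv), MeOH, 0 °C → reflux
Reagents that add atoms: none
Why: Double alkylation of a malonate: SN2 at one allylic bromide gives 3, whose enolate closes by intramolecular SN2′ displacement (3-exo-trig) because the E-alkene keeps the second CH2Br out of reach for five-ring closure.

Step 2
Reactants: 4 rac-dimethyl 2-vinylcyclopropane-1,1-dicarboxylate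
Product: 5 dimethyl (R)-2-vinylcyclopropane-1,1-dicarboxylate
Conditions: preparative chiral SFC, cellulose tris(3,5-dimethylphenylcarbamate) phase, CO2/iPrOH
Reagents that add atoms: none
Why: Physical resolution on a chiral stationary phase, the shortest access for a neutral diester with no salt-forming handle; the absolute configuration of the collected enantiomer is to be confirmed before use.

Step 3
Reactants: 6 2-deoxy-L-ribose
Product: 7 2-deoxy-3,4-O-isopropylidene-L-erythro-pentopyranose
Conditions: 2-methoxypropene, PPTS (cat.), EtOAc, 0 °C → rt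
Reagents that add atoms: 2-methoxypropene, C=C(C)OC
Why: Kinetic acetalisation with an enol ether: in the pyranose form the two cis secondary hydroxyls (future O5 and O6) are the only free vicinal pair, so the cis-fused dioxolane forms there and C3 stays masked as the lactol.

Step 4
Reactants: 7 2-deoxy-3,4-O-isopropylidene-L-erythro-pentopyranose
Product: 9 2-[(4R,5S)-5-(hydroxymethyl)-2,2-dimethyl-1,3-dioxolan-4-yl]ethanol, via open-chain hydroxy aldehyde 8 (not isolated)
Conditions: NaBH4, EtOH, 0 °C → rt
Reagents that add atoms: none
Why: Borohydride reduces the aldehyde tautomer 8 that is in equilibrium with the lactol, releasing both primary alcohols without touching C5 or C6.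

Step 5
Reactants: 9 2-[(4R,5S)-5-(hydroxymethyl)-2,2-dimethyl-1,3-dioxolan-4-yl]ethanol
Product: 10 [(4S,5R)-5-[2-(tert-butyldiphenylsilyloxy)ethyl]-2,2-dimethyl-1,3-dioxolan-4-yl]methanol
Conditions: TBDPSCl (1.0 equiv), imidazole, CH2Cl2, −20 °C
Reagents that add atoms: tert-butyl(chloro)diphenylsilane, CC(C)(C)[Si](Cl)(c1ccccc1)c1ccccc1
Why: Sterically controlled monosilylation: the C3 hydroxyl sits on an unbranched ethylene arm, whereas the C7 hydroxyl is neopentyl-like next to the cis-substituted dioxolane carbon, so the bulky chloride should prefer C3. The regioisomer and the bis-ether are separable and can be returned to 9 with fluoride.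

Step 6
Reactants: 10 [(4S,5R)-5-[2-(tert-butyldiphenylsilyloxy)ethyl]-2,2-dimethyl-1,3-dioxolan-4-yl]methanol
Product: 11 (4R,5R)-5-[2-(tert-butyldiphenylsilyloxy)ethyl]-2,2-dimethyl-1,3-dioxolane-4-carbaldehyde
Conditions: DMP, NaHCO3, CH2Cl2, 0 °C → rt
Reagents that add atoms: none
Why: Dess–Martin oxidation under buffered, base-free conditions, chosen to avoid epimerisation of the cis-dioxolane aldehyde at C6; 11 is used at once.

Step 7
Reactants: 5 dimethyl (R)-2-vinylcyclopropane-1,1-dicarboxylate; 11 (4R,5R)-5-[2-(tert-butyldiphenylsilyloxy)ethyl]-2,2-dimethyl-1,3-dioxolane-4-carbaldehyde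
Product: 12 dimethyl (2R,5S)-2-[(4R,5R)-5-[2-(tert-butyldiphenylsilyloxy)ethyl]-2,2-dimethyl-1,3-dioxolan-4-yl]-5-vinyloxolane-3,3-dicarboxylate
Conditions: Sn(OTf)2 (10 mol%), 2,6-di-tert-butylpyridine (10 mol%), 5 (1.5 equiv), CH2Cl2 (0.5 M), 0 °C → rt
Reagents that add atoms: none
Why: Sn(OTf)2 chelates the two ester carbonyls of 5 and polarises the C8–C10 bond; the carbonyl oxygen of 11 then attacks C10 from the rear in an SN2-like, strain-releasing step on the contact ion pair, so C10 is inverted from R to S. The oxocarbenium/tin malonate ion pair closes by addition of the malonate carbon C8 to C7, an aldol-type 5-(enolexo)-endo-trig closure that is awkward for neutral carbonyls but routine for oxocarbenium ions; this forms ring B through the bonds O–C10 and C7–C8. The closest known reaction type is the divalent tin triflate-catalysed formal [3+2] annulation of donor–acceptor cyclopropane-1,1-diesters with aldehydes, which gives 2,5-cis-tetrahydrofurans with inversion at the donor carbon; vinyl donors and aliphatic aldehydes belong to its substrate class. C7 is set in the ring closure: an envelope transition state from the E-oxocarbenium ion places the C10 vinyl and the C7 dioxolanyl group pseudo-equatorial, which gives the cis ring and hence 7R from 10S. The step needs stereospecific inversion (no free allyl cation), which the weakly stabilising unsubstituted vinyl donor, low temperature, high concentration and a non-ionising solvent should secure. It also needs cis closure against the C6 centre, which on its own would favour attack anti to the C6–O bond, that is, on the other face of C7, so the ring transition state has to override it. The acetonide keeps the C6 substituent compact, which should limit that penalty, and any diastereomer arising from racemised 5 is separable because 11 is a single enantiomer. The hindered pyridine scavenges adventitious triflic acid and so protects the acetonide and the silyl ether.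

Step 8
Reactants: 12 dimethyl (2R,5S)-2-[(4R,5R)-5-[2-(tert-butyldiphenylsilyloxy)ethyl]-2,2-dimethyl-1,3-dioxolan-4-yl]-5-vinyloxolane-3,3-dicarboxylate
Product: 13 methyl (2R,5S)-2-[(4R,5R)-5-[2-(tert-butyldiphenylsilyloxy)ethyl]-2,2-dimethyl-1,3-dioxolan-4-yl]-5-vinyloxolane-3-carboxylate (C8 epimers)
Conditions: LiCl, H2O (2 equiv), DMSO, 150 °C
Reagents that add atoms: none
Why: Krapcho dealkoxycarbonylation: chloride demethylates one ester, the half-ester loses CO2 and the ester enolate is protonated by water. Ring opening by β-elimination of the ring oxygen is stereoelectronically disfavoured because the C7–O bond is orthogonal to the enolate π system, and C8 is a transient stereocentre of no consequence.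

Step 9
Reactants: 13 methyl (2R,5S)-2-[(4R,5R)-5-[2-(tert-butyldiphenylsilyloxy)ethyl]-2,2-dimethyl-1,3-dioxolan-4-yl]-5-vinyloxolane-3-carboxylate
Product: 14 (2R,5S)-2-[(4R,5R)-5-[2-(tert-butyldiphenylsilyloxy)ethyl]-2,2-dimethyl-1,3-dioxolan-4-yl]-5-vinyloxolane-3-carboxylic acid (C8 epimers)
Conditions: LiOH·H2O, THF/MeOH/H2O, 40 °C; then dilute HCl to pH 4, 0 °C
Reagents that add atoms: lithium hydroxide, [Li+].[OH-]
Why: Saponification of the remaining ester; silyl ether, acetonide and vinyl group are inert to hydroxide at this temperature, and acidification only to pH 4 spares the acetonide.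

Step 10
Reactants: 14 (2R,5S)-2-[(4R,5R)-5-[2-(tert-butyldiphenylsilyloxy)ethyl]-2,2-dimethyl-1,3-dioxolan-4-yl]-5-vinyloxolane-3-carboxylic acid
Product: 16 (2R,5S)-2-[(4S,5R)-5-[2-(tert-butyldiphenylsilyloxy)ethyl]-2,2-dimethyl-1,3-dioxolan-4-yl]-5-vinyloxolane, via thiohydroxamate ester 15 (not isolated)
Conditions: 2-mercaptopyridine N-oxide, DCC, DMAP (cat.), CH2Cl2, dark, 0 °C → rt; then t-BuSH (2 equiv), hν (tungsten lamp), 10 °C
Reagents that add atoms: none
Why: Barton decarboxylation: 15 fragments under visible light to the C8 radical, which takes hydrogen from the thiol. The radical is homoallylic to the vinyl group (only a reversible three-ring closure is open to it) and does not expel the β ring oxygen, so C7 and C10 are untouched; limited thiol and short irradiation keep thiol–ene addition to the vinyl group down.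

Step 11
Reactants: 16 (2R,5S)-2-[(4S,5R)-5-[2-(tert-butyldiphenylsilyloxy)ethyl]-2,2-dimethyl-1,3-dioxolan-4-yl]-5-vinyloxolane
Product: 17 1-[(2S,5R)-5-[(4S,5R)-5-[2-(tert-butyldiphenylsilyloxy)ethyl]-2,2-dimethyl-1,3-dioxolan-4-yl]oxolan-2-yl]ethan-1-one
Conditions: PdCl2(Quinox) (5 mol%), AgSbF6 (12 mol%), aq. TBHP, CH2Cl2, 0 °C → rt
Reagents that add atoms: tert-butyl hydroperoxide, CC(C)(C)OO
Why: Wacker-type oxidation with a cationic quinoline–oxazoline palladium catalyst and TBHP, chosen because it gives methyl ketones from allylic ethers where the PdCl2/CuCl/O2 system drifts toward the aldehyde. Its near-neutral medium should not epimerise C10.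

Step 12
Reactants: 17 1-[(2S,5R)-5-[(4S,5R)-5-[2-(tert-butyldiphenylsilyloxy)ethyl]-2,2-dimethyl-1,3-dioxolan-4-yl]oxolan-2-yl]ethan-1-one
Product: 18 (1S)-1-[(2S,5R)-5-[(4S,5R)-5-[2-(tert-butyldiphenylsilyloxy)ethyl]-2,2-dimethyl-1,3-dioxolan-4-yl]oxolan-2-yl]ethan-1-ol
Conditions: LiBH(sBu)3, THF, −78 °C; then H2O
Reagents that add atoms: none
Why: Felkin–Anh reduction of an α-alkoxy ketone by a bulky, non-chelating hydride: the C10–O bond lies anti to the incoming hydride, which passes the C10–H, giving the threo (10S,11S) alcohol. A chelated mode would give the erythro epimer.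

Step 13
Reactants: 19 4-hydroxybenzaldehyde
Product: 20 4-(methoxymethoxy)benzaldehyde
Conditions: MOMCl, iPr2NEt, CH2Cl2, 0 °C → rt
Reagents that add atoms: chloromethyl methyl ether, COCCl
Why: Phenol O-alkylation to an aryl acetal that is stable to base, fluoride and oxidant in all later steps and falls in the final acid step.

Step 14
Reactants: 20 4-(methoxymethoxy)benzaldehyde; 21 methyl 2-[bis(2,2,2-trifluoroethoxy)phosphoryl]acetate
Product: 22 methyl (Z)-3-[4-(methoxymethoxy)phenyl]prop-2-enoate
Conditions: KN(SiMe3)2, 18-crown-6, THF, −78 °C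
Reagents that add atoms: none
Why: Still–Gennari olefination: the electron-poor phosphonate under dissociating conditions eliminates quickly from the kinetically formed adduct, which gives the Z-cinnamate.

Step 15
Reactants: 22 methyl (Z)-3-[4-(methoxymethoxy)phenyl]prop-2-enoate
Product: 23 (Z)-3-[4-(methoxymethoxy)phenyl]prop-2-enoic acid
Conditions: LiOH·H2O, THF/H2O, rt; then 1 M HCl to pH 3, 0 °C
Reagents that add atoms: lithium hydroxide, [Li+].[OH-]
Why: Mild saponification; hydroxide does not isomerise the Z-cinnamate and the aryl acetal is base-stable. Purification of the acid allows removal of any E-isomer before coupling.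

Step 16
Reactants: 18 (1S)-1-[(2S,5R)-5-[(4S,5R)-5-[2-(tert-butyldiphenylsilyloxy)ethyl]-2,2-dimethyl-1,3-dioxolan-4-yl]oxolan-2-yl]ethan-1-ol; 23 (Z)-3-[4-(methoxymethoxy)phenyl]prop-2-enoic acid
Product: 24 (1S)-1-[(2S,5R)-5-[(4S,5R)-5-[2-(tert-butyldiphenylsilyloxy)ethyl]-2,2-dimethyl-1,3-dioxolan-4-yl]oxolan-2-yl]ethyl (Z)-3-[4-(methoxymethoxy)phenyl]prop-2-enoate
Conditions: DCC, DMAP (0.2 equiv), CH2Cl2, 0 °C → rt, dark
Reagents that add atoms: none
Why: Steglich esterification: the C11 hydroxyl is the only free hydroxyl in 18, so no selectivity question arises, and C11 keeps its configuration because the acyl–oxygen bond is the one formed. Low temperature, little DMAP and exclusion of light limit Z-to-E isomerisation of the activated acid.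

Step 17
Reactants: 24 (1S)-1-[(2S,5R)-5-[(4S,5R)-5-[2-(tert-butyldiphenylsilyloxy)ethyl]-2,2-dimethyl-1,3-dioxolan-4-yl]oxolan-2-yl]ethyl (Z)-3-[4-(methoxymethoxy)phenyl]prop-2-enoate
Product: 25 (1S)-1-[(2S,5R)-5-[(4S,5R)-5-(2-hydroxyethyl)-2,2-dimethyl-1,3-dioxolan-4-yl]oxolan-2-yl]ethyl (Z)-3-[4-(methoxymethoxy)phenyl]prop-2-enoate
Conditions: Bu4NF, AcOH (1:1), THF, 0 °C → rt
Reagents that add atoms: none
Why: Fluoride cleavage of the silyl ether, buffered with acetic acid so that the ester is not attacked and the Z-alkene is not isomerised.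

Step 18
Reactants: 25 (1S)-1-[(2S,5R)-5-[(4S,5R)-5-(2-hydroxyethyl)-2,2-dimethyl-1,3-dioxolan-4-yl]oxolan-2-yl]ethyl (Z)-3-[4-(methoxymethoxy)phenyl]prop-2-enoate
Product: 26 (1S)-1-[(2S,5R)-5-[(4S,5R)-2,2-dimethyl-5-(2-oxoethyl)-1,3-dioxolan-4-yl]oxolan-2-yl]ethyl (Z)-3-[4-(methoxymethoxy)phenyl]prop-2-enoate
Conditions: DMP, NaHCO3, CH2Cl2, 0 °C → rt
Reagents that add atoms: none
Why: Buffered Dess–Martin oxidation of the primary alcohol; the β-alkoxy aldehyde is used at once to avoid elimination of O5.

Step 19
Reactants: 26 (1S)-1-[(2S,5R)-5-[(4S,5R)-2,2-dimethyl-5-(2-oxoethyl)-1,3-dioxolan-4-yl]oxolan-2-yl]ethyl (Z)-3-[4-(methoxymethoxy)phenyl]prop-2-enoate; 21 methyl 2-[bis(2,2,2-trifluoroethoxy)phosphoryl]acetate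
Product: 27 methyl (Z)-4-[(4R,5S)-5-[(2R,5S)-5-[(1S)-1-[(Z)-3-[4-(methoxymethoxy)phenyl]prop-2-enoyloxy]ethyl]oxolan-2-yl]-2,2-dimethyl-1,3-dioxolan-4-yl]but-2-enoate
Conditions: KN(SiMe3)2, 18-crown-6, THF, −78 °C
Reagents that add atoms: none
Why: Second Still–Gennari olefination, now on an aliphatic aldehyde, sets the Z C2=C3 alkene required for ring closure. The stabilised phosphonate anion at −78 °C is too weakly basic to eliminate O5 or to attack the ester.

Step 20
Reactants: 27 methyl (Z)-4-[(4R,5S)-5-[(2R,5S)-5-[(1S)-1-[(Z)-3-[4-(methoxymethoxy)phenyl]prop-2-enoyloxy]ethyl]oxolan-2-yl]-2,2-dimethyl-1,3-dioxolan-4-yl]but-2-enoate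
Product: 29 (1S)-1-[(2S,5R)-5-[(S)-hydroxy[(2R)-6-oxo-3,6-dihydro-2H-pyran-2-yl]methyl]oxolan-2-yl]ethyl (Z)-3-(4-hydroxyphenyl)prop-2-enoate, via seco triol methyl ester 28 (not isolated)
Conditions: TFA/H2O (9:1), CH2Cl2, 0 °C → rt; then toluene azeotrope
Reagents that add atoms: none
Why: Acid hydrolysis removes the acetonide and the aryl methoxymethyl group; in 28 the Z-alkene holds the C5 hydroxyl next to the ester, so it lactonises to the six-membered ring, while the C6 hydroxyl would have to form a seven-membered ring. No base is present, so oxa-Michael addition of the C6 hydroxyl and ester migration are avoided.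

## Compound list

1 | dimethyl malonate | COC(=O)CC(=O)OC | starting material
2 | (E)-1,4-dibromobut-2-ene | BrC/C=C/CBr | starting material
3 | dimethyl 2-[(E)-4-bromobut-2-enyl]malonate (formed in situ) | COC(=O)C(C/C=C/CBr)C(=O)OC | intermediate
4 | rac-dimethyl 2-vinylcyclopropane-1,1-dicarboxylate | C=CC1CC1(C(=O)OC)C(=O)OC | intermediate
5 | dimethyl (R)-2-vinylcyclopropane-1,1-dicarboxylate | C=C[C@H]1CC1(C(=O)OC)C(=O)OC | intermediate
6 | 2-deoxy-L-ribose | OC[C@H](O)[C@H](O)CC=O | starting material
7 | 2-deoxy-3,4-O-isopropylidene-L-erythro-pentopyranose (anomer mixture) | O1C[C@@H]2OC(C)(C)O[C@@H]2CC1O | intermediate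
8 | 2-deoxy-3,4-O-isopropylidene-aldehydo-L-erythro-pentose (formed in situ) | OC[C@@H]1OC(C)(C)O[C@@H]1CC=O | intermediate
9 | 2-[(4R,5S)-5-(hydroxymethyl)-2,2-dimethyl-1,3-dioxolan-4-yl]ethanol | OC[C@@H]1OC(C)(C)O[C@@H]1CCO | intermediate
10 | [(4S,5R)-5-[2-(tert-butyldiphenylsilyloxy)ethyl]-2,2-dimethyl-1,3-dioxolan-4-yl]methanol | OC[C@@H]1OC(C)(C)O[C@@H]1CCO[Si](c2ccccc2)(c3ccccc3)C(C)(C)C | intermediate
11 | (4R,5R)-5-[2-(tert-butyldiphenylsilyloxy)ethyl]-2,2-dimethyl-1,3-dioxolane-4-carbaldehyde | O=C[C@@H]1OC(C)(C)O[C@@H]1CCO[Si](c2ccccc2)(c3ccccc3)C(C)(C)C | intermediate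
12 | dimethyl (2R,5S)-2-[(4R,5R)-5-[2-(tert-butyldiphenylsilyloxy)ethyl]-2,2-dimethyl-1,3-dioxolan-4-yl]-5-vinyloxolane-3,3-dicarboxylate | C=C[C@@H]1CC(C(=O)OC)(C(=O)OC)[C@H]([C@@H]2OC(C)(C)O[C@@H]2CCO[Si](c3ccccc3)(c4ccccc4)C(C)(C)C)O1 | intermediate
13 | methyl (2R,5S)-2-[(4R,5R)-5-[2-(tert-butyldiphenylsilyloxy)ethyl]-2,2-dimethyl-1,3-dioxolan-4-yl]-5-vinyloxolane-3-carboxylate (C8 epimers) | C=C[C@@H]1CC(C(=O)OC)[C@H]([C@@H]2OC(C)(C)O[C@@H]2CCO[Si](c3ccccc3)(c4ccccc4)C(C)(C)C)O1 | intermediate
14 | (2R,5S)-2-[(4R,5R)-5-[2-(tert-butyldiphenylsilyloxy)ethyl]-2,2-dimethyl-1,3-dioxolan-4-yl]-5-vinyloxolane-3-carboxylic acid (C8 epimers) | C=C[C@@H]1CC(C(=O)O)[C@H]([C@@H]2OC(C)(C)O[C@@H]2CCO[Si](c3ccccc3)(c4ccccc4)C(C)(C)C)O1 | intermediate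
15 | 2-thioxopyridin-1(2H)-yl ester of 14 (formed in situ) | C=C[C@@H]1CC(C(=O)ON5C=CC=CC5=S)[C@H]([C@@H]2OC(C)(C)O[C@@H]2CCO[Si](c3ccccc3)(c4ccccc4)C(C)(C)C)O1 | intermediate
16 | (2R,5S)-2-[(4S,5R)-5-[2-(tert-butyldiphenylsilyloxy)ethyl]-2,2-dimethyl-1,3-dioxolan-4-yl]-5-vinyloxolane | C=C[C@@H]1CC[C@H]([C@@H]2OC(C)(C)O[C@@H]2CCO[Si](c3ccccc3)(c4ccccc4)C(C)(C)C)O1 | intermediate
17 | 1-[(2S,5R)-5-[(4S,5R)-5-[2-(tert-butyldiphenylsilyloxy)ethyl]-2,2-dimethyl-1,3-dioxolan-4-yl]oxolan-2-yl]ethan-1-one | CC(=O)[C@@H]1CC[C@H]([C@@H]2OC(C)(C)O[C@@H]2CCO[Si](c3ccccc3)(c4ccccc4)C(C)(C)C)O1 | intermediate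
18 | (1S)-1-[(2S,5R)-5-[(4S,5R)-5-[2-(tert-butyldiphenylsilyloxy)ethyl]-2,2-dimethyl-1,3-dioxolan-4-yl]oxolan-2-yl]ethan-1-ol | C[C@H](O)[C@@H]1CC[C@H]([C@@H]2OC(C)(C)O[C@@H]2CCO[Si](c3ccccc3)(c4ccccc4)C(C)(C)C)O1 | intermediate
19 | 4-hydroxybenzaldehyde | O=Cc1ccc(O)cc1 | starting material
20 | 4-(methoxymethoxy)benzaldehyde | O=Cc1ccc(OCOC)cc1 | intermediate
21 | methyl 2-[bis(2,2,2-trifluoroethoxy)phosphoryl]acetate | COC(=O)CP(=O)(OCC(F)(F)F)OCC(F)(F)F | starting material
22 | methyl (Z)-3-[4-(methoxymethoxy)phenyl]prop-2-enoate | COC(=O)/C=C\c1ccc(OCOC)cc1 | intermediate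
23 | (Z)-3-[4-(methoxymethoxy)phenyl]prop-2-enoic acid | OC(=O)/C=C\c1ccc(OCOC)cc1 | intermediate
24 | (1S)-1-[(2S,5R)-5-[(4S,5R)-5-[2-(tert-butyldiphenylsilyloxy)ethyl]-2,2-dimethyl-1,3-dioxolan-4-yl]oxolan-2-yl]ethyl (Z)-3-[4-(methoxymethoxy)phenyl]prop-2-enoate | C[C@H](OC(=O)/C=C\c1ccc(OCOC)cc1)[C@@H]1CC[C@H]([C@@H]2OC(C)(C)O[C@@H]2CCO[Si](c3ccccc3)(c4ccccc4)C(C)(C)C)O1 | intermediate
25 | (1S)-1-[(2S,5R)-5-[(4S,5R)-5-(2-hydroxyethyl)-2,2-dimethyl-1,3-dioxolan-4-yl]oxolan-2-yl]ethyl (Z)-3-[4-(methoxymethoxy)phenyl]prop-2-enoate | C[C@H](OC(=O)/C=C\c1ccc(OCOC)cc1)[C@@H]1CC[C@H]([C@@H]2OC(C)(C)O[C@@H]2CCO)O1 | intermediate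
26 | (1S)-1-[(2S,5R)-5-[(4S,5R)-2,2-dimethyl-5-(2-oxoethyl)-1,3-dioxolan-4-yl]oxolan-2-yl]ethyl (Z)-3-[4-(methoxymethoxy)phenyl]prop-2-enoate | C[C@H](OC(=O)/C=C\c1ccc(OCOC)cc1)[C@@H]1CC[C@H]([C@@H]2OC(C)(C)O[C@@H]2CC=O)O1 | intermediate
27 | methyl (Z)-4-[(4R,5S)-5-[(2R,5S)-5-[(1S)-1-[(Z)-3-[4-(methoxymethoxy)phenyl]prop-2-enoyloxy]ethyl]oxolan-2-yl]-2,2-dimethyl-1,3-dioxolan-4-yl]but-2-enoate | C[C@H](OC(=O)/C=C\c1ccc(OCOC)cc1)[C@@H]1CC[C@H]([C@@H]2OC(C)(C)O[C@@H]2C/C=C\C(=O)OC)O1 | intermediate
28 | methyl (2Z,5R,6R)-5,6-dihydroxy-6-[(2R,5S)-5-[(1S)-1-[(Z)-3-(4-hydroxyphenyl)prop-2-enoyloxy]ethyl]oxolan-2-yl]hex-2-enoate (formed in situ) | C[C@H](OC(=O)/C=C\c1ccc(O)cc1)[C@@H]1CC[C@H]([C@H](O)[C@H](O)C/C=C\C(=O)OC)O1 | intermediate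
29 | (1S)-1-[(2S,5R)-5-[(S)-hydroxy[(2R)-6-oxo-3,6-dihydro-2H-pyran-2-yl]methyl]oxolan-2-yl]ethyl (Z)-3-(4-hydroxyphenyl)prop-2-enoate | C[C@H](OC(=O)/C=C\c1ccc(O)cc1)[C@@H]1CC[C@H]([C@H](O)[C@H]2CC=CC(=O)O2)O1 | target

## Step count and least certain steps

Total: 20 steps. Longest linear sequence: 15 steps from 6 (steps 3–12 and 16–20); the cyclopropane branch (steps 1–2) joins at step 7 and the acid branch (steps 13–15) at step 16.

Step 7 (key step). The most likely failures are loss of stereospecificity and erosion of cis selectivity. Ionisation of the Lewis acid-bound cyclopropane can outrun capture, because the inductively deactivated, doubly oxygenated aldehyde is a weaker oxygen nucleophile than a simple aldehyde. The ring closure must also go against the facial preference of the C6 centre, and the dioxolane oxygens may sequester the catalyst. A stronger Lewis acid at lower temperature would be tried first. The fallback abandons the annulation and sets out from 11: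
- Addition of but-3-enylmagnesium bromide gives the C7 carbinol mixture 1-[(4S,5R)-5-[2-(tert-butyldiphenylsilyloxy)ethyl]-2,2-dimethyl-1,3-dioxolan-4-yl]pent-4-en-1-ol F1.
- Dess–Martin oxidation gives the ketone 1-[(4R,5R)-5-[2-(tert-butyldiphenylsilyloxy)ethyl]-2,2-dimethyl-1,3-dioxolan-4-yl]pent-4-en-1-one F2.
- Reduction with LiBH(sBu)3, where the Felkin preference of C6 now works in favour, should give the (7R)-carbinol F3.
- Cross-metathesis with (Z)-but-2-ene-1,4-diyl diacetate and the second-generation Grubbs catalyst RuCl2(H2IMes)(PCy3)(=CHPh) gives the (E)-allylic acetate F4.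
- Zerovalent palladium-catalysed cycloetherification (Pd2(dba)3·CHCl3 with a chiral trans-1,2-diaminocyclohexane bis(2-diphenylphosphinobenzamide) ligand chosen to enforce the cis ring) closes ring B.

The fallback comes back to the route at 16 and makes steps 1, 2 and 7–10 unnecessary.

Step 11. The oxidation may lose regiocontrol, because coordination of palladium to the ring oxygen can direct oxygen to the terminal carbon, and C10 may epimerise next to the new ketone. Fallback from 16: Mukaiyama hydration (Co(acac)2, PhSiH3, O2) places oxygen at C11 through the secondary radical and gives the epimeric carbinol mixture 1-[(2S,5R)-5-(dioxolanyl)oxolan-2-yl]ethanol F5. Dess–Martin oxidation of F5 returns to the route at 17.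

Step 12. The facial selectivity may be poor or reversed if lithium chelates the ring oxygen and the carbonyl, which delivers hydride to the other face. Fallback from 17: deliberate chelation-controlled reduction with Zn(BH4)2 gives the (11R)-carbinol F6. Mitsunobu esterification of F6 with 23 (PPh3, DIAD) inverts C11 under neutral conditions and comes back at 24, which also removes step 16.

Step 16. The Z-alkene of the activated acid may isomerise through reversible conjugate addition of DMAP to the acylpyridinium ion, and the hindered carbinol may acylate slowly. Fallback from 18: esterification with [bis(2,2,2-trifluoroethoxy)phosphoryl]acetic acid (DCC) gives the C11 phosphonoacetate F7. Still–Gennari olefination of F7 with 20 (KN(SiMe3)2, 18-crown-6, −78 °C) builds the Z-cinnamate on the substrate under kinetic control and returns at 24.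

Step 20. Acid strong enough for the aryl acetal may isomerise the electron-rich Z-cinnamate by protonation at the ester carbonyl, lactonisation may stop at the seco stage, or the free hydroxyl may be trifluoroacetylated. Fallback from 27, in two stages: aqueous acetic acid (80%, 45 °C) removes only the acetonide and closes the lactone, giving the phenol-protected lactone (methoxymethyl ether of the target) F8. A non-protic cleavage of the aryl acetal with Me3SiOTf/2,2′-bipyridyl followed by water then returns to the route at 29.

## Further compounds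

F1 | step 7 | 1-[(4S,5R)-5-[2-(tert-butyldiphenylsilyloxy)ethyl]-2,2-dimethyl-1,3-dioxolan-4-yl]pent-4-en-1-ol (C7 epimers) | C=CCCC(O)[C@@H]1OC(C)(C)O[C@@H]1CCO[Si](c2ccccc2)(c3ccccc3)C(C)(C)C
F2 | step 7 | 1-[(4R,5R)-5-[2-(tert-butyldiphenylsilyloxy)ethyl]-2,2-dimethyl-1,3-dioxolan-4-yl]pent-4-en-1-one | C=CCCC(=O)[C@@H]1OC(C)(C)O[C@@H]1CCO[Si](c2ccccc2)(c3ccccc3)C(C)(C)C
F3 | step 7 | (1R)-1-[(4S,5R)-5-[2-(tert-butyldiphenylsilyloxy)ethyl]-2,2-dimethyl-1,3-dioxolan-4-yl]pent-4-en-1-ol | C=CCC[C@@H](O)[C@@H]1OC(C)(C)O[C@@H]1CCO[Si](c2ccccc2)(c3ccccc3)C(C)(C)C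
F4 | step 7 | (2E,6R)-6-[(4S,5R)-5-[2-(tert-butyldiphenylsilyloxy)ethyl]-2,2-dimethyl-1,3-dioxolan-4-yl]-6-hydroxyhex-2-enyl acetate | CC(=O)OC/C=C/CC[C@@H](O)[C@@H]1OC(C)(C)O[C@@H]1CCO[Si](c2ccccc2)(c3ccccc3)C(C)(C)C
F5 | step 11 | 1-[(2S,5R)-5-[(4S,5R)-5-[2-(tert-butyldiphenylsilyloxy)ethyl]-2,2-dimethyl-1,3-dioxolan-4-yl]oxolan-2-yl]ethanol (C11 epimers) | CC(O)[C@@H]1CC[C@H]([C@@H]2OC(C)(C)O[C@@H]2CCO[Si](c3ccccc3)(c4ccccc4)C(C)(C)C)O1
F6 | step 12 | (1R)-1-[(2S,5R)-5-[(4S,5R)-5-[2-(tert-butyldiphenylsilyloxy)ethyl]-2,2-dimethyl-1,3-dioxolan-4-yl]oxolan-2-yl]ethan-1-ol | C[C@@H](O)[C@@H]1CC[C@H]([C@@H]2OC(C)(C)O[C@@H]2CCO[Si](c3ccccc3)(c4ccccc4)C(C)(C)C)O1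
F7 | step 16 | (1S)-1-[(2S,5R)-5-[(4S,5R)-5-[2-(tert-butyldiphenylsilyloxy)ethyl]-2,2-dimethyl-1,3-dioxolan-4-yl]oxolan-2-yl]ethyl 2-[bis(2,2,2-trifluoroethoxy)phosphoryl]acetate | C[C@H](OC(=O)CP(=O)(OCC(F)(F)F)OCC(F)(F)F)[C@@H]1CC[C@H]([C@@H]2OC(C)(C)O[C@@H]2CCO[Si](c3ccccc3)(c4ccccc4)C(C)(C)C)O1
F8 | step 20 | (1S)-1-[(2S,5R)-5-[(S)-hydroxy[(2R)-6-oxo-3,6-dihydro-2H-pyran-2-yl]methyl]oxolan-2-yl]ethyl (Z)-3-[4-(methoxymethoxy)phenyl]prop-2-enoate | C[C@H](OC(=O)/C=C\c1ccc(OCOC)cc1)[C@@H]1CC[C@H]([C@H](O)[C@H]2CC=CC(=O)O2)O1
A1 | alternative 1 | saturated δ-lactone with C6 tert-butyldimethylsilyl ether and C11 4-methoxybenzyl ether | C[C@H](OCc1ccc(OC)cc1)[C@@H]1CC[C@H]([C@H](O[Si](C)(C)C(C)(C)C)[C@H]2CCCC(=O)O2)O1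
A2 | alternative 1 | silylated cyclopentanone aldol (2-substituted cyclopentanone) | C[C@H](OCc1ccc(OC)cc1)[C@@H]1CC[C@H]([C@H](O[Si](C)(C)C(C)(C)C)[C@H]2CCCC2=O)O1
A3 | alternative 1 | (2R,5S)-5-[(1S)-1-(4-methoxybenzyloxy)ethyl]oxolane-2-carbaldehyde | C[C@H](OCc1ccc(OC)cc1)[C@@H]1CC[C@H](C=O)O1
A4 | alternative 1 | cyclopentanone | O=C1CCCC1
A5 | alternative 2 | (2R,5S)-2-[(E)-4-(4-methoxybenzyloxy)but-1-enyl]-5-vinyloxolane | C=C[C@@H]1CC[C@H](/C=C/CCOCc2ccc(OC)cc2)O1
A6 | alternative 2 | meso 7-oxabicyclo[2.2.1]hept-2-ene | C1=CC2CCC1O2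
A7 | alternative 2 | 4-(4-methoxybenzyloxy)but-1-ene | C=CCCOCc1ccc(OC)cc1
A8 | alternative 3 | cis-tetrahydrofuran diol N-acyl camphorsultam | C[C@H](O)[C@@H]1CC[C@H]([C@H](O)C(=O)N2[C@H]3C[C@@H]4CC[C@@]3(CS2(=O)=O)C4(C)C)O1
A9 | alternative 3 | N-[(2E,6E)-octa-2,6-dienoyl]camphorsultam | C/C=C/CC/C=C/C(=O)N1[C@H]2C[C@@H]3CC[C@@]2(CS1(=O)=O)C3(C)C
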